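**Remark on the chemistry:** (−)-epiafzelechin (1) is taken from the chiral pool (sold as a natural-product reference substance), so C2 and C3 of the upper unit are bought; every other stereocentre is made in the route.

## Retrosynthetic overview

1. The target is (−)-epiafzelechin 3-O-gallate-(4β→6)-(−)-epicatechin 3-O-gallate; both gallates (Steglich) and all thirteen benzyl ethers (hydrogenolysis) are dealt with last, on the 3,3''-diol of the benzylated dimer.
2. Key disconnection: pyran ring C of the lower unit is opened at C4–C4a and at O1–C8a, giving an aryne (C4a≡C8a) of the phloroglucinol ring that already hangs on C4 of the upper unit, and a γ-chloro alkoxide carrying O1, C2, C3, C4 and ring B.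
3. Enabling feature: in ring A of the lower unit, C8a (bearing O1) and C4a (bearing C4) are neighbours and C4a is flanked by the C5 oxygen, so in the aryne the C5–O group sends the alkoxide to C8a and leaves the carbanion on C4a; because this ring is attached through C6 (para to C8a), a symmetric 2,6-bis(benzyloxy)-4-hydroxyphenyl group on the upper C4 fixes the 4→6 linkage.
4. Aryne precursor: (−)-epiafzelechin, C4 oxidation, Friedel–Crafts arylation (sets 4β), ortho-bromination, retro-Brook shift, triflation. Chloro alcohol: Evans syn glycolate aldol (sets C2 and C3 of the lower unit), reduction, chlorination.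
5. Ring order: upper rings A, B, C from the chiral pool; lower ring A enters as an arene and lower ring B with the aldol fragment; lower ring C is the only ring made and is closed last.

Key step: step 13

## Route

Step 1
Reactants: 1 (−)-epiafzelechin
Product: 2 5,7,4'-tri-O-benzyl-(−)-epiafzelechin
Conditions: BnBr (3.3 equiv), K2CO3, DMF, 0 °C to rt
Reagents that add atoms: benzyl bromide, BrCc1ccccc1
Why: Williamson O-alkylation in which carbonate deprotonates only the three phenols, so the secondary 3-hydroxyl stays free and C2 and C3 are untouched.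

Step 2
Reactants: 2 5,7,4'-tri-O-benzyl-(−)-epiafzelechin
Product: 3 5,7,4'-tri-O-benzyl-4β-(2-ethoxyethoxy)epiafzelechin
Conditions: DDQ, 2-ethoxyethanol, CH2Cl2, rt
Reagents that add atoms: 2-ethoxyethanol, CCOCCO
Why: Benzylic oxidation in which DDQ abstracts the C4 hydride (activated by the ring A oxygens) and the alcohol captures the cation anti to the 2-aryl and 3-hydroxyl groups, which should set the 4β (3,4-trans) ether, a known way to activate C4 of benzylated flavan-3-ols.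

Step 3
Reactants: 3 5,7,4'-tri-O-benzyl-4β-(2-ethoxyethoxy)epiafzelechin
Product: 4 3-O-allyl-5,7,4'-tri-O-benzyl-4β-(2-ethoxyethoxy)epiafzelechin
Conditions: NaH, allyl bromide, DMF, 0 °C to rt
Reagents that add atoms: allyl bromide, C=CCBr
Why: Williamson etherification of the sodium 3-alkoxide; the allyl ether is chosen because it should survive Lewis acid, organolithium and alkoxide and can later be removed beside benzyl ethers.

Step 4
Reactants: 5 3,5-bis(benzyloxy)phenol
Product: 6 [3,5-bis(benzyloxy)phenoxy]triisopropylsilane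
Conditions: i-Pr3SiCl, imidazole, DMF, rt
Reagents that add atoms: chlorotriisopropylsilane, CC(C)[Si](Cl)(C(C)C)C(C)C
Why: Standard silylation of a phenol; the bulky silyl group is meant to shield both ring positions ortho to this oxygen in step 5.

Step 5
Reactants: 4 3-O-allyl-5,7,4'-tri-O-benzyl-4β-(2-ethoxyethoxy)epiafzelechin; 6 [3,5-bis(benzyloxy)phenoxy]triisopropylsilane (4 equiv)
Product: 7 3-O-allyl-5,7,4'-tri-O-benzyl-4β-[2,6-bis(benzyloxy)-4-(triisopropylsilyloxy)phenyl]epiafzelechin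
Conditions: TMSOTf, CH2Cl2, −78 to −40 °C
Reagents that add atoms: none
Why: Friedel–Crafts arylation in which TMSOTf ionises the chelating 2-ethoxyethoxy group to the C4 cation, the excess arene attacks through its position between the two benzyloxy groups (para to the shielded silyloxy group), and approach anti to the 3-O-allyl and 2-aryl groups should set the new C4 centre as 4β (3,4-trans), as is general for 2,3-cis flavan-4-yl cations.

Step 6
Reactants: 7 3-O-allyl-5,7,4'-tri-O-benzyl-4β-[2,6-bis(benzyloxy)-4-(triisopropylsilyloxy)phenyl]epiafzelechin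
Product: 8 3-O-allyl-5,7,4'-tri-O-benzyl-4β-[2,6-bis(benzyloxy)-4-hydroxyphenyl]epiafzelechin
Conditions: tetrabutylammonium fluoride, AcOH, THF, 0 °C
Reagents that add atoms: none
Why: Fluoride cleavage of an aryl silyl ether, buffered with acetic acid so that no other group is exposed to base.

Step 7
Reactants: 8 3-O-allyl-5,7,4'-tri-O-benzyl-4β-[2,6-bis(benzyloxy)-4-hydroxyphenyl]epiafzelechin
Product: 9 3-O-allyl-5,7,4'-tri-O-benzyl-4β-[2,6-bis(benzyloxy)-3-bromo-4-hydroxyphenyl]epiafzelechin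
Conditions: NBS (1.0 equiv), i-Pr2NH (cat.), CH2Cl2, −78 °C
Reagents that add atoms: N-bromosuccinimide, O=C1CCC(=O)N1Br
Why: Amine-catalysed electrophilic ortho-bromination of the only free phenol, which should be the most activated ring and whose two ortho positions are equivalent, so that one bromine marks the future C4a.

Step 8
Reactants: 9 3-O-allyl-5,7,4'-tri-O-benzyl-4β-[2,6-bis(benzyloxy)-3-bromo-4-hydroxyphenyl]epiafzelechin
Product: 13 3-O-allyl-5,7,4'-tri-O-benzyl-4β-[2,6-bis(benzyloxy)-4-(trifluoromethanesulfonyloxy)-3-(trimethylsilyl)phenyl]epiafzelechin, via trimethylsilyl ether 10 (not isolated), via aryllithium 11 (not isolated), via lithium phenoxide 12 (not isolated)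
Conditions: HMDS, THF, 65 °C, then concentrate; n-BuLi (1.05 equiv), THF, −100 °C; Tf2O, −100 to −78 °C
Reagents that add atoms: hexamethyldisilazane, C[Si](C)(C)N[Si](C)(C)C; trifluoromethanesulfonic anhydride, O=S(=O)(OS(=O)(=O)C(F)(F)F)C(F)(F)F
Why: Standard preparation of an ortho-silylaryl triflate by O-silylation, bromine–lithium exchange (faster than any deprotonation at −100 °C), 1,3 O-to-C silyl shift (retro-Brook rearrangement) and O-triflation of the resulting phenoxide.

Step 9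
Reactants: 14 2-(allyloxy)acetic acid; 15 (S)-4-benzyloxazolidin-2-one
Product: 17 (S)-3-[2-(allyloxy)acetyl]-4-benzyloxazolidin-2-one, via mixed anhydride 16 (not isolated)
Conditions: t-BuCOCl, Et3N, THF, −20 °C; then 15, LiCl, −20 °C to rt
Reagents that add atoms: none
Why: N-acylation of the oxazolidinone by the mixed pivalic anhydride, which is attacked at its less hindered glycolyl carbonyl.

Step 10
Reactants: 17 (S)-3-[2-(allyloxy)acetyl]-4-benzyloxazolidin-2-one; 18 3,4-bis(benzyloxy)benzaldehyde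
Product: 21 (S)-3-[(2S,3R)-2-(allyloxy)-3-(3,4-bis(benzyloxy)phenyl)-3-hydroxypropanoyl]-4-benzyloxazolidin-2-one, via boron enolate 19 (not isolated), via boron aldolate 20 (not isolated)
Conditions: Bu2BOTf, i-Pr2NEt, CH2Cl2, 0 °C; then 18, −78 to 0 °C; pH 7 buffer, MeOH, 30% H2O2, 0 °C
Reagents that add atoms: none
Why: Evans syn aldol reaction in which the (Z)-boron enolate reacts through a closed chair (Zimmerman–Traxler) transition state on the face away from the auxiliary benzyl group, which should set both new centres as (2S,3R), the future C3 and C2 of the lower unit.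

Step 11
Reactants: 21 (S)-3-[(2S,3R)-2-(allyloxy)-3-(3,4-bis(benzyloxy)phenyl)-3-hydroxypropanoyl]-4-benzyloxazolidin-2-one
Product: 22 (1R,2R)-2-(allyloxy)-1-[3,4-bis(benzyloxy)phenyl]propane-1,3-diol
Conditions: LiBH4, MeOH (1 equiv), THF, 0 °C
Reagents that add atoms: none
Why: Reductive cleavage of the imide to the primary alcohol with release of the auxiliary, leaving both stereocentres untouched.

Step 12
Reactants: 22 (1R,2R)-2-(allyloxy)-1-[3,4-bis(benzyloxy)phenyl]propane-1,3-diol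
Product: 24 (1R,2S)-2-(allyloxy)-1-[3,4-bis(benzyloxy)phenyl]-3-chloropropan-1-ol, via primary mesylate 23 (not isolated)
Conditions: MsCl (1.05 equiv), 2,4,6-collidine, CH2Cl2, −10 °C; then LiCl, DMF, 45 °C
Reagents that add atoms: lithium chloride, [Li+].[Cl-]
Why: Selective sulfonylation of the primary hydroxyl followed by SN2 displacement with chloride (Finkelstein-type), a chloride being wanted because it is a poor leaving group towards the neighbouring alkoxide of step 13.

Step 13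
Reactants: 13 3-O-allyl-5,7,4'-tri-O-benzyl-4β-[2,6-bis(benzyloxy)-4-(trifluoromethanesulfonyloxy)-3-(trimethylsilyl)phenyl]epiafzelechin; 24 (1R,2S)-2-(allyloxy)-1-[3,4-bis(benzyloxy)phenyl]-3-chloropropan-1-ol (2.2 equiv)
Product: 28 3-O-allyl-5,7,4'-tri-O-benzylepiafzelechin-(4β→6)-3-O-allyl-5,7,3',4'-tetra-O-benzylepicatechin, via potassium alkoxide 25 (not isolated), via aryne 26 (not isolated), via aryl anion 27 (not isolated)
Conditions: 24, KH, 18-crown-6, THF, 0 °C (solution decanted from excess KH); then 13, CsF, THF, −20 °C to rt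
Reagents that add atoms: none
Why: Proposed new method: fluoride (or the alkoxide itself) attacks silicon of 13 and the ortho-triflate leaves to give aryne 26 (C4a≡C8a of the future ring A), alkoxide 25 adds to C8a, the aryne carbon remote from the C5 benzyloxy group, so that the carbanion of 27 sits on C4a next to that inductively stabilising oxygen, and this aryl anion then displaces chloride from the tethered CH2Cl. The closest known reaction types are the Parham cycloalkylation of ortho-lithiated aryl 3-halopropyl ethers to chromans and the aryne annulations in which an O-nucleophile adds and the aryl anion is caught by a tethered electrophile (for example salicylate esters giving xanthones); what is new is a γ-chloroalkoxide as partner, so that the electrophile is an sp3 carbon. Ring C of the lower unit closes in the 6-exo-tet mode (C4a attacks C4 and chloride leaves outside the ring). No stereocentre is created: C2 and C3 come from 24 with retention because the carbinol C–O bond is never broken, and C4 is a methylene. The step needs (a) O-attack at C8a and not at C4a, secured by the C5 oxygen beside the triple bond while C8 on the other side carries only hydrogen, (b) C-alkylation faster than protonation of 27, secured by a fully pre-formed alkoxide in THF with no O–H partner, and (c) survival of 25, secured by the poor chloride leaving group and low temperature, which keep 4-exo-tet oxetane closure slow, and by the allyl ether on O3, which can neither migrate to the neighbouring alkoxide nor be attacked by the aryl anion.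

Step 14
Reactants: 28 3-O-allyl-5,7,4'-tri-O-benzylepiafzelechin-(4β→6)-3-O-allyl-5,7,3',4'-tetra-O-benzylepicatechin
Product: 30 5,7,4'-tri-O-benzylepiafzelechin-(4β→6)-5,7,3',4'-tetra-O-benzylepicatechin, via bis-propenyl ether 29 (not isolated)
Conditions: [Ir(COD)(PMePh2)2]PF6 (cat., activated with H2, then degassed), THF, rt; then 0.1 M aq. HCl, acetone, rt
Reagents that add atoms: none
Why: Iridium hydride-catalysed isomerisation of both allyl ethers to prop-1-enyl ethers followed by mild acid hydrolysis of these enol ethers, conditions under which benzyl ethers and the interflavan bond should be inert.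

Step 15
Reactants: 30 5,7,4'-tri-O-benzylepiafzelechin-(4β→6)-5,7,3',4'-tetra-O-benzylepicatechin; 31 3,4,5-tris(benzyloxy)benzoic acid (3 equiv)
Product: 32 5,7,4'-tri-O-benzyl-3-O-[3,4,5-tris(benzyloxy)benzoyl]epiafzelechin-(4β→6)-5,7,3',4'-tetra-O-benzyl-3-O-[3,4,5-tris(benzyloxy)benzoyl]epicatechin
Conditions: DCC, DMAP, CH2Cl2, rt
Reagents that add atoms: none
Why: Steglich esterification of both secondary 3-hydroxyls with the benzyl-protected gallic acid, with retention because no C–O bond at C3 is broken.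

Step 16
Reactants: 32 5,7,4'-tri-O-benzyl-3-O-[3,4,5-tris(benzyloxy)benzoyl]epiafzelechin-(4β→6)-5,7,3',4'-tetra-O-benzyl-3-O-[3,4,5-tris(benzyloxy)benzoyl]epicatechin
Product: 33 epiafzelechin 3-O-gallate-(4β→6)-epicatechin 3-O-gallate (CNP0169607.1)
Conditions: H2 (1 atm), Pd(OH)2/C, THF/MeOH/H2O, rt
Reagents that add atoms: none
Why: Hydrogenolysis of all thirteen benzyl ethers, under which the gallate esters, the interflavan C–C bond and the ring ethers of flavans are expected to survive.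

## Compound list

1 | (−)-epiafzelechin, (2R,3R)-2-(4-hydroxyphenyl)chroman-3,5,7-triol | O[C@@H]1Cc2c(O)cc(O)cc2O[C@@H]1c1ccc(O)cc1 | starting material
2 | 5,7,4'-tri-O-benzyl-(−)-epiafzelechin | O[C@@H]1Cc2c(OCc3ccccc3)cc(OCc3ccccc3)cc2O[C@@H]1c1ccc(OCc2ccccc2)cc1 | intermediate
3 | 5,7,4'-tri-O-benzyl-4β-(2-ethoxyethoxy)epiafzelechin (2,3-cis, 3,4-trans) | O[C@@H]1[C@@H](OCCOCC)c2c(OCc3ccccc3)cc(OCc3ccccc3)cc2O[C@@H]1c1ccc(OCc2ccccc2)cc1 | intermediate
4 | 3-O-allyl-5,7,4'-tri-O-benzyl-4β-(2-ethoxyethoxy)epiafzelechin | C=CCO[C@@H]1[C@@H](OCCOCC)c2c(OCc3ccccc3)cc(OCc3ccccc3)cc2O[C@@H]1c1ccc(OCc2ccccc2)cc1 | intermediate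
5 | 3,5-bis(benzyloxy)phenol | Oc1cc(OCc2ccccc2)cc(OCc2ccccc2)c1 | starting material
6 | [3,5-bis(benzyloxy)phenoxy]triisopropylsilane | CC(C)[Si](Oc1cc(OCc2ccccc2)cc(OCc2ccccc2)c1)(C(C)C)C(C)C | intermediate
7 | 3-O-allyl-5,7,4'-tri-O-benzyl-4β-[2,6-bis(benzyloxy)-4-(triisopropylsilyloxy)phenyl]epiafzelechin (2,3-cis, 3,4-trans) | C=CCO[C@@H]1[C@@H](c2c(OCc3ccccc3)cc(O[Si](C(C)C)(C(C)C)C(C)C)cc2OCc2ccccc2)c2c(OCc3ccccc3)cc(OCc3ccccc3)cc2O[C@@H]1c1ccc(OCc2ccccc2)cc1 | intermediate
8 | 3-O-allyl-5,7,4'-tri-O-benzyl-4β-[2,6-bis(benzyloxy)-4-hydroxyphenyl]epiafzelechin | C=CCO[C@@H]1[C@@H](c2c(OCc3ccccc3)cc(O)cc2OCc2ccccc2)c2c(OCc3ccccc3)cc(OCc3ccccc3)cc2O[C@@H]1c1ccc(OCc2ccccc2)cc1 | intermediate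
9 | 3-O-allyl-5,7,4'-tri-O-benzyl-4β-[2,6-bis(benzyloxy)-3-bromo-4-hydroxyphenyl]epiafzelechin | C=CCO[C@@H]1[C@@H](c2c(OCc3ccccc3)c(Br)c(O)cc2OCc2ccccc2)c2c(OCc3ccccc3)cc(OCc3ccccc3)cc2O[C@@H]1c1ccc(OCc2ccccc2)cc1 | intermediate
10 | O-trimethylsilyl ether of 9 | C=CCO[C@@H]1[C@@H](c2c(OCc3ccccc3)c(Br)c(O[Si](C)(C)C)cc2OCc2ccccc2)c2c(OCc3ccccc3)cc(OCc3ccccc3)cc2O[C@@H]1c1ccc(OCc2ccccc2)cc1 | intermediate (not isolated)
11 | aryllithium from 10 (lithium in place of bromine) | C=CCO[C@@H]1[C@@H](c2c(OCc3ccccc3)c([Li])c(O[Si](C)(C)C)cc2OCc2ccccc2)c2c(OCc3ccccc3)cc(OCc3ccccc3)cc2O[C@@H]1c1ccc(OCc2ccccc2)cc1 | intermediate (not isolated)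
12 | lithium 3,5-bis(benzyloxy)-4-(flavan-4β-yl)-2-(trimethylsilyl)phenoxide | C=CCO[C@@H]1[C@@H](c2c(OCc3ccccc3)c([Si](C)(C)C)c([O-])cc2OCc2ccccc2)c2c(OCc3ccccc3)cc(OCc3ccccc3)cc2O[C@@H]1c1ccc(OCc2ccccc2)cc1.[Li+] | intermediate (not isolated)
13 | 3-O-allyl-5,7,4'-tri-O-benzyl-4β-[2,6-bis(benzyloxy)-4-(trifluoromethanesulfonyloxy)-3-(trimethylsilyl)phenyl]epiafzelechin (aryne precursor) | C=CCO[C@@H]1[C@@H](c2c(OCc3ccccc3)c([Si](C)(C)C)c(OS(=O)(=O)C(F)(F)F)cc2OCc2ccccc2)c2c(OCc3ccccc3)cc(OCc3ccccc3)cc2O[C@@H]1c1ccc(OCc2ccccc2)cc1 | intermediate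
14 | 2-(allyloxy)acetic acid | C=CCOCC(=O)O | starting material
15 | (S)-4-benzyloxazolidin-2-one | O=C1N[C@@H](Cc2ccccc2)CO1 | starting material
16 | 2-(allyloxy)acetic pivalic anhydride | C=CCOCC(=O)OC(=O)C(C)(C)C | intermediate (not isolated)
17 | (S)-3-[2-(allyloxy)acetyl]-4-benzyloxazolidin-2-one | C=CCOCC(=O)N1[C@@H](Cc2ccccc2)COC1=O | intermediate
18 | 3,4-bis(benzyloxy)benzaldehyde | O=Cc1ccc(OCc2ccccc2)c(OCc2ccccc2)c1 | starting material
19 | (Z)-dibutylboron enolate of 17 | C=CCO/C=C(\OB(CCCC)CCCC)N1[C@@H](Cc2ccccc2)COC1=O | intermediate (not isolated)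
20 | dibutylboron aldolate of 21 | O=C(N1[C@@H](Cc2ccccc2)COC1=O)[C@@H](OCC=C)[C@@H](c1ccc(OCc2ccccc2)c(OCc2ccccc2)c1)OB(CCCC)CCCC | intermediate (not isolated)
21 | (S)-3-[(2S,3R)-2-(allyloxy)-3-(3,4-bis(benzyloxy)phenyl)-3-hydroxypropanoyl]-4-benzyloxazolidin-2-one | O=C(N1[C@@H](Cc2ccccc2)COC1=O)[C@@H](OCC=C)[C@@H](c1ccc(OCc2ccccc2)c(OCc2ccccc2)c1)O | intermediate
22 | (1R,2R)-2-(allyloxy)-1-[3,4-bis(benzyloxy)phenyl]propane-1,3-diol | OC[C@@H](OCC=C)[C@@H](c1ccc(OCc2ccccc2)c(OCc2ccccc2)c1)O | intermediate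
23 | (2R,3R)-2-(allyloxy)-3-[3,4-bis(benzyloxy)phenyl]-3-hydroxypropyl methanesulfonate | CS(=O)(=O)OC[C@@H](OCC=C)[C@@H](c1ccc(OCc2ccccc2)c(OCc2ccccc2)c1)O | intermediate (not isolated)
24 | (1R,2S)-2-(allyloxy)-1-[3,4-bis(benzyloxy)phenyl]-3-chloropropan-1-ol | ClC[C@@H](OCC=C)[C@@H](c1ccc(OCc2ccccc2)c(OCc2ccccc2)c1)O | intermediate
25 | potassium alkoxide of 24 | ClC[C@@H](OCC=C)[C@@H](c1ccc(OCc2ccccc2)c(OCc2ccccc2)c1)[O-].[K+] | intermediate (not isolated)
26 | aryne from 13 (triple bond between the former silyl and triflate carbons) | C=CCO[C@@H]1[C@@H](C2=C(OCc3ccccc3)C#CC=C2OCc2ccccc2)c2c(OCc3ccccc3)cc(OCc3ccccc3)cc2O[C@@H]1c1ccc(OCc2ccccc2)cc1 | intermediate (not isolated)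
27 | potassium aryl anion: O-aryl ether of 24 on C8a with the carbanion on C4a | C=CCO[C@@H]1[C@@H](c2c(OCc3ccccc3)[c-]c(O[C@H](c3ccc(OCc4ccccc4)c(OCc4ccccc4)c3)[C@H](OCC=C)CCl)cc2OCc2ccccc2)c2c(OCc3ccccc3)cc(OCc3ccccc3)cc2O[C@@H]1c1ccc(OCc2ccccc2)cc1.[K+] | intermediate (not isolated)
28 | 3-O-allyl-5,7,4'-tri-O-benzylepiafzelechin-(4β→6)-3-O-allyl-5,7,3',4'-tetra-O-benzylepicatechin | C=CCO[C@@H]1[C@@H](c2c(OCc4ccccc4)cc3c(c2OCc4ccccc4)C[C@@H](OCC=C)[C@@H](c2ccc(OCc4ccccc4)c(OCc4ccccc4)c2)O3)c2c(OCc3ccccc3)cc(OCc3ccccc3)cc2O[C@@H]1c1ccc(OCc2ccccc2)cc1 | intermediate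
29 | bis[(E)-prop-1-enyl] ether corresponding to 28 | C/C=C/O[C@@H]1[C@@H](c2c(OCc4ccccc4)cc3c(c2OCc4ccccc4)C[C@@H](O/C=C/C)[C@@H](c2ccc(OCc4ccccc4)c(OCc4ccccc4)c2)O3)c2c(OCc3ccccc3)cc(OCc3ccccc3)cc2O[C@@H]1c1ccc(OCc2ccccc2)cc1 | intermediate (not isolated)
30 | 5,7,4'-tri-O-benzylepiafzelechin-(4β→6)-5,7,3',4'-tetra-O-benzylepicatechin (3,3''-diol) | O[C@@H]1[C@@H](c2c(OCc4ccccc4)cc3c(c2OCc4ccccc4)C[C@@H](O)[C@@H](c2ccc(OCc4ccccc4)c(OCc4ccccc4)c2)O3)c2c(OCc3ccccc3)cc(OCc3ccccc3)cc2O[C@@H]1c1ccc(OCc2ccccc2)cc1 | intermediate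
31 | 3,4,5-tris(benzyloxy)benzoic acid | OC(=O)c1cc(OCc2ccccc2)c(OCc2ccccc2)c(OCc2ccccc2)c1 | starting material
32 | trideca-O-benzyl ether of the target (3,3''-bis[3,4,5-tris(benzyloxy)benzoate] of 30) | O=C(O[C@@H]1[C@@H](c2c(OCc4ccccc4)cc3c(c2OCc4ccccc4)C[C@@H](OC(=O)c2cc(OCc4ccccc4)c(OCc4ccccc4)c(OCc4ccccc4)c2)[C@@H](c2ccc(OCc4ccccc4)c(OCc4ccccc4)c2)O3)c2c(OCc3ccccc3)cc(OCc3ccccc3)cc2O[C@@H]1c1ccc(OCc2ccccc2)cc1)c1cc(OCc2ccccc2)c(OCc2ccccc2)c(OCc2ccccc2)c1 | intermediate
33 | epiafzelechin 3-O-gallate-(4β→6)-epicatechin 3-O-gallate (CNP0169607.1) | O=C(O[C@@H]1[C@@H](c2c(O)cc3c(c2O)C[C@@H](OC(=O)c2cc(O)c(O)c(O)c2)[C@@H](c2ccc(O)c(O)c2)O3)c2c(O)cc(O)cc2O[C@@H]1c1ccc(O)cc1)c1cc(O)c(O)c(O)c1 | target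

## Step count and risks

Total step count: 16. Longest linear sequence: 11 steps (steps 1, 2, 3, 5, 6, 7, 8, 13, 14, 15, 16).

Steps most likely to fail:

1. Step 13 (proposed new method). What may go wrong: protonation of the aryl anion, or transfer of the charge to a neighbouring benzylic CH2, before ring closure; closure of the alkoxide to an oxetane; or O-attack at the wrong aryne carbon. The fallback forms the same ring in separate known steps, sets out from bromophenol 9 and chloro alcohol 24, and comes back at 28. Mitsunobu inversion of 24 with 4-nitrobenzoic acid (PPh3, diisopropyl azodicarboxylate, THF, 0 °C) would give the anti 4-nitrobenzoate F1. Methanolysis (K2CO3, MeOH, 0 °C) would give the (1S,2S)-chloro alcohol F2. A second Mitsunobu reaction, of F2 with phenol 9 (PPh3, diisopropyl azodicarboxylate, toluene, 0 °C), would form the O1–C2 bond with inversion and so give the (1R,2S)-configured ortho-bromoaryl ether F3. Bromine–lithium exchange (n-BuLi, THF, −100 °C to rt) would give the aryllithium F4, which closes ring C onto CH2Cl by Parham cycloalkylation to give 28.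

2. Step 5. What may go wrong: attack of the C4 cation ortho to the silyloxy group (wrong regiochemistry, leading towards the 4→8 series) or self-condensation of 4 through its own ring A. The fallback removes the regiochemical question, sets out from 4 and comes back at 7. The cation from 4 would be captured by phloroglucinol itself (large excess, BF3·OEt2, THF/CH2Cl2, −20 °C), whose three ring positions are equivalent, to give the 4β-(2,4,6-trihydroxyphenyl) adduct F5. The least hindered, para hydroxyl would be silylated (i-Pr3SiCl, imidazole, DMF, −20 °C) to give the mono-silyl ether F6. Benzylation of the two flanking hydroxyls (BnBr, K2CO3, acetone) would then return 7.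

3. Step 7. What may go wrong: competing bromination of ring A of the upper unit, or double bromination. The fallback replaces electrophilic substitution by directed metalation, sets out from 8 and comes back at 13, so that steps 7 and 8 are both bypassed. Isopropyl isocyanate (Et3N cat., CH2Cl2) would give the N-isopropyl carbamate F7. In one flask, N-silylation (t-BuMe2SiOTf, TMEDA, Et2O, 0 °C) would give the N-silyl carbamate F8, and carbamate-directed ortho-lithiation (n-BuLi, TMEDA, −78 °C) with Me3SiCl quench would give the ortho-silylated N-silyl carbamate F9, which loses its N-silyl group on aqueous NaHSO4 work-up to give the ortho-(trimethylsilyl)aryl carbamate F10. DBU and Et2NH (MeCN, 40 °C) would cleave the carbamate to the silyl phenol F11, which is triflated in the same flask with PhNTf2 to give 13.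

## Further compounds

F1 | step 13 | (1S,2S)-2-(allyloxy)-1-[3,4-bis(benzyloxy)phenyl]-3-chloropropyl 4-nitrobenzoate | ClC[C@@H](OCC=C)[C@H](c1ccc(OCc2ccccc2)c(OCc2ccccc2)c1)OC(=O)c1ccc([N+](=O)[O-])cc1
F2 | step 13 | (1S,2S)-2-(allyloxy)-1-[3,4-bis(benzyloxy)phenyl]-3-chloropropan-1-ol | ClC[C@@H](OCC=C)[C@H](c1ccc(OCc2ccccc2)c(OCc2ccccc2)c1)O
F3 | step 13 | aryl ether of 9 with the (1R,2S)-2-(allyloxy)-1-[3,4-bis(benzyloxy)phenyl]-3-chloropropyl group on the phenol oxygen (bromine ortho to the ether) | C=CCO[C@@H]1[C@@H](c2c(OCc3ccccc3)c(Br)c(O[C@H](c3ccc(OCc4ccccc4)c(OCc4ccccc4)c3)[C@H](OCC=C)CCl)cc2OCc2ccccc2)c2c(OCc3ccccc3)cc(OCc3ccccc3)cc2O[C@@H]1c1ccc(OCc2ccccc2)cc1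
F4 | step 13 | aryllithium from F3 (lithium in place of bromine) | C=CCO[C@@H]1[C@@H](c2c(OCc3ccccc3)c([Li])c(O[C@H](c3ccc(OCc4ccccc4)c(OCc4ccccc4)c3)[C@H](OCC=C)CCl)cc2OCc2ccccc2)c2c(OCc3ccccc3)cc(OCc3ccccc3)cc2O[C@@H]1c1ccc(OCc2ccccc2)cc1
F5 | step 5 | 3-O-allyl-5,7,4'-tri-O-benzyl-4β-(2,4,6-trihydroxyphenyl)epiafzelechin | C=CCO[C@@H]1[C@@H](c2c(O)cc(O)cc2O)c2c(OCc3ccccc3)cc(OCc3ccccc3)cc2O[C@@H]1c1ccc(OCc2ccccc2)cc1
F6 | step 5 | 3-O-allyl-5,7,4'-tri-O-benzyl-4β-[2,6-dihydroxy-4-(triisopropylsilyloxy)phenyl]epiafzelechin | C=CCO[C@@H]1[C@@H](c2c(O)cc(O[Si](C(C)C)(C(C)C)C(C)C)cc2O)c2c(OCc3ccccc3)cc(OCc3ccccc3)cc2O[C@@H]1c1ccc(OCc2ccccc2)cc1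
F7 | step 7 | N-isopropyl carbamate of phenol 8 | C=CCO[C@@H]1[C@@H](c2c(OCc3ccccc3)cc(OC(=O)NC(C)C)cc2OCc2ccccc2)c2c(OCc3ccccc3)cc(OCc3ccccc3)cc2O[C@@H]1c1ccc(OCc2ccccc2)cc1
F8 | step 7 | N-(tert-butyldimethylsilyl)-N-isopropyl carbamate of phenol 8 | C=CCO[C@@H]1[C@@H](c2c(OCc3ccccc3)cc(OC(=O)N(C(C)C)[Si](C)(C)C(C)(C)C)cc2OCc2ccccc2)c2c(OCc3ccccc3)cc(OCc3ccccc3)cc2O[C@@H]1c1ccc(OCc2ccccc2)cc1
F9 | step 7 | ortho-trimethylsilylated N-silyl carbamate | C=CCO[C@@H]1[C@@H](c2c(OCc3ccccc3)c([Si](C)(C)C)c(OC(=O)N(C(C)C)[Si](C)(C)C(C)(C)C)cc2OCc2ccccc2)c2c(OCc3ccccc3)cc(OCc3ccccc3)cc2O[C@@H]1c1ccc(OCc2ccccc2)cc1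
F10 | step 7 | ortho-(trimethylsilyl)aryl N-isopropyl carbamate | C=CCO[C@@H]1[C@@H](c2c(OCc3ccccc3)c([Si](C)(C)C)c(OC(=O)NC(C)C)cc2OCc2ccccc2)c2c(OCc3ccccc3)cc(OCc3ccccc3)cc2O[C@@H]1c1ccc(OCc2ccccc2)cc1
F11 | step 7 | 3-O-allyl-5,7,4'-tri-O-benzyl-4β-[2,6-bis(benzyloxy)-4-hydroxy-3-(trimethylsilyl)phenyl]epiafzelechin | C=CCO[C@@H]1[C@@H](c2c(OCc3ccccc3)c([Si](C)(C)C)c(O)cc2OCc2ccccc2)c2c(OCc3ccccc3)cc(OCc3ccccc3)cc2O[C@@H]1c1ccc(OCc2ccccc2)cc1
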